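Everything rests on forming the tetrasubstituted C11=C12 alkene last. That bond is shared by ring A (C1, C14, C13, C12, C11, C15) and the butenolide (O, C10, C11, C12, C18), while C11 is also a bridgehead of the twelve-membered ring; without it the target reduces to a simple monocyclic ketone. One intramolecular Horner–Wadsworth–Emmons reaction creates C11=C12, closes ring A across the macrocycle and places C10–O and C18 cis, ready to lactonise. Its precursor 23 is a twelve-membered C11 ketone (4-methylidene, 7E-alkene, TBS ethers at C6 and C10) whose C1 carries a CH2CH2CH(CO2Me)P(O)(OEt)2 chain, attached only after a stereochemically neutral C3–C4 Suzuki ring closure.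

Key step: step 16

Remarks
- Numbering (target atoms): C1 ring-fusion CH; C2, C3 CH2; C4 (=C20H2); C5 CH2; C6 CH–OAc; C7=C8 (C19 methyl); C9 CH2; C10 CH–O (lactone); C11=C12; C13, C14 CH2 of ring A; C15 CMe2 (C16, C17); C18 lactone C=O. The target is 1R,6S,10R,7E. Compounds 23, 24 and 27 were checked atom by atom and share this configuration.
- Design choices: the acidic phosphonoacetate is attached one step before it is used, so it never meets enolate, borane or palladium chemistry. The macrocycle is closed at a bond whose formation creates no stereocentre, so C1, C6 and C10 are all set on small or acyclic material by chiral catalysts or reagents.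
- Metal enolates and the phosphonate carbanion are treated as the deprotonated forms of the numbered compounds and carry no number of their own.
- The sense of induction in steps 1 and 5 is assigned by analogy with simpler substrates. Both antipodes of each chiral controller are available.

Step 1
Reactants: 1 5,6-dihydro-2H-pyran-2-one; 2 potassium vinyltrifluoroborate
Product: 3 (R)-4-vinyltetrahydro-2H-pyran-2-one
Conditions: [Rh(cod)2]BF4 (3 mol %), (R)-BINAP (3.3 mol %), 2 (2 equiv), toluene/H2O 10:1, 80 °C
Reagents that add atoms: potassium vinyltrifluoroborate (2), C=C[B-](F)(F)F.[K+]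
Why: Hayashi–Miyaura-type rhodium-catalysed asymmetric 1,4-addition of an alkenylboron reagent to an unsaturated lactone; the (R)-BINAP pocket lets the vinylrhodium species insert on one alkene face only, which by analogy with the known sense for six-membered cyclic acceptors gives the R lactone and so fixes C1 by catalyst control.

Step 2
Reactants: 3 (R)-4-vinyltetrahydro-2H-pyran-2-one
Product: 5 (S)-3,3-dimethyl-4-vinyltetrahydro-2H-pyran-2-one, via monomethyl lactone 4 (not isolated)
Conditions: LDA (1.1 equiv), THF, −78 °C, then MeI; second charge of LDA (1.3 equiv), −78 °C, then MeI, DMPU, −78 → −20 °C, one flask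
Reagents that add atoms: iodomethane, CI
Why: Two consecutive lactone enolate methylations build the C15 gem-dimethyl group (C16, C17); the stereocentre made by the first methylation vanishes in the second, and C1–H is not acidic, so C1 is untouched (its descriptor changes only through CIP priorities).

Step 3
Reactants: 5 (S)-3,3-dimethyl-4-vinyltetrahydro-2H-pyran-2-one
Product: 6 (S)-4-(2-hydroxyethyl)-3,3-dimethylhex-5-en-2-one (in equilibrium with its cyclic hemiketal)
Conditions: MeLi (1.05 equiv), Et2O/THF, −78 °C; then H2O
Reagents that add atoms: methyllithium, [Li]C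
Why: Mono-addition of an organolithium to a lactone: the lithium hemiketal formed at low temperature resists collapse and the α-quaternary centre slows a second attack, so C10 is added, the C11 ketone appears and the C13 alcohol is released in one operation.

Step 4
Reactants: 6 (S)-4-(2-hydroxyethyl)-3,3-dimethylhex-5-en-2-one
Product: 7 (S)-3,3-dimethyl-4-[2-(triethylsilyloxy)ethyl]hex-5-en-2-one
Conditions: TESCl, imidazole, CH2Cl2, 0 °C
Reagents that add atoms: chlorotriethylsilane, CC[Si](Cl)(CC)CC
Why: Routine silylation that traps the primary alcohol of the open form and thereby drains the hemiketal; TES is chosen because it can later be removed beside secondary TBS ethers.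

Step 5
Reactants: 8 3-methylbut-2-enal; 9 2,3-dibromopropene
Product: 11 (S)-2-bromo-6-methylhepta-1,5-dien-4-ol, via trimethylsilyl ether 10 (not isolated)
Conditions: CrBr3 (10 mol %), N-[2-(4-isopropyl-4,5-dihydrooxazol-2-yl)-6-methylphenyl]methanesulfonamide (11 mol %, antipode for Si-face attack), Et3N (20 mol %), Mn (2 equiv), Co(phthalocyanine) (1 mol %), TMSCl (1.5 equiv), 2,6-lutidine, THF, 0 → 23 °C; then 1 M HCl, THF, 0 °C
Reagents that add atoms: 2,3-dibromopropene (9), C=C(Br)CBr
Why: Catalytic asymmetric Nozaki–Hiyama–Kishi 2-haloallylation: the allylic C–Br bond of 9 is activated to a 2-bromoallylchromium species held by the chiral sulfonamide ligand, which adds 1,2 to the enal through a cyclic transition state on the Si face and sets C6 as S by catalyst control, the alkenyl bromide staying inert.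

Step 6
Reactants: 11 (S)-2-bromo-6-methylhepta-1,5-dien-4-ol
Product: 12 (S)-2-bromo-4-(tert-butyldimethylsilyloxy)-6-methylhepta-1,5-diene
Conditions: TBSCl, imidazole, DMF, 23 °C
Reagents that add atoms: tert-butyldimethylsilyl chloride, CC(C)(C)[Si](C)(C)Cl
Why: Routine silyl ether formation; TBS withstands the enolate, borane and palladium steps ahead and is removed together with the O10 group at the end.

Step 7
Reactants: 12 (S)-2-bromo-4-(tert-butyldimethylsilyloxy)-6-methylhepta-1,5-diene
Product: 13 (2E,4S)-6-bromo-4-(tert-butyldimethylsilyloxy)-2-methylhepta-2,6-dien-1-ol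
Conditions: SeO2 (0.3 equiv), t-BuOOH (3 equiv), salicylic acid (10 mol %), CH2Cl2, 0 → 23 °C, stopped before over-oxidation
Reagents that add atoms: selenium dioxide, O=[Se]=O; tert-butyl hydroperoxide, CC(C)(C)OO
Why: Riley-type allylic oxidation (ene reaction, then [2,3]-sigmatropic shift) attacks the electron-richer trisubstituted alkene at the methyl group trans to C6, which delivers the E allylic alcohol needed for the 7E-alkene, while the bromoalkene is too electron-poor to compete.

Step 8
Reactants: 13 (2E,4S)-6-bromo-4-(tert-butyldimethylsilyloxy)-2-methylhepta-2,6-dien-1-ol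
Product: 14 (4S,5E)-2,7-dibromo-4-(tert-butyldimethylsilyloxy)-6-methylhepta-1,5-diene
Conditions: CBr4, PPh3, CH2Cl2, −20 → 0 °C
Reagents that add atoms: tetrabromomethane, BrC(Br)(Br)Br
Why: Appel reaction of a primary allylic alcohol, an SN2 displacement on the oxyphosphonium salt that keeps the E geometry and the C6 silyl ether.

Step 9
Reactants: 7 (S)-3,3-dimethyl-4-[2-(triethylsilyloxy)ethyl]hex-5-en-2-one; 14 (4S,5E)-2,7-dibromo-4-(tert-butyldimethylsilyloxy)-6-methylhepta-1,5-diene
Product: 15 (3S,8E,10S)-12-bromo-10-(tert-butyldimethylsilyloxy)-4,4,8-trimethyl-3-[2-(triethylsilyloxy)ethyl]trideca-1,8,12-trien-5-one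
Conditions: 7, LDA (1.05 equiv), THF, −78 °C; then 14 (0.9 equiv), DMPU, −78 → −30 °C
Reagents that add atoms: none
Why: Kinetic enolate alkylation: C15 is quaternary, so 7 can be deprotonated only at C10, and the unhindered lithium enolate displaces the primary allylic bromide by SN2 to form C9–C10, the alkenyl bromide being inert; no stereocentre is formed.

Step 10
Reactants: 15 the acyclic C11 ketone
Product: 16 (3S,6R,8E,10S)-12-bromo-10-(tert-butyldimethylsilyloxy)-6-hydroxy-4,4,8-trimethyl-3-[2-(triethylsilyloxy)ethyl]trideca-1,8,12-trien-5-one (10R in target numbering)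
Conditions: NaHMDS (1.2 equiv), THF, −78 °C; (camphorylsulfonyl)oxaziridine (1.5 equiv, antipode chosen for the 10R acyloin), −78 °C; AcOH quench at −78 °C
Reagents that add atoms: (camphorylsulfonyl)oxaziridine (drawn without its configuration), CC1(C)C2CCC13CS(=O)(=O)N4OC34C2
Why: Davis-type asymmetric enolate hydroxylation: the bulky tert-alkyl group enforces the Z-enolate and the chosen oxaziridine transfers oxygen to the face giving 10R, alkenes and silyl ethers being inert to this oxidant and any 10S epimer being a separable diastereomer.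

Step 11
Reactants: 16 the 10R acyloin
Product: 17 (3S,6R,8E,10S)-12-bromo-6,10-bis(tert-butyldimethylsilyloxy)-4,4,8-trimethyl-3-[2-(triethylsilyloxy)ethyl]trideca-1,8,12-trien-5-one
Conditions: TBSOTf, 2,6-lutidine, CH2Cl2, −78 → 0 °C
Reagents that add atoms: tert-butyldimethylsilyl triflate, CC(C)(C)[Si](C)(C)OS(=O)(=O)C(F)(F)F
Why: A silyl triflate with a hindered pyridine base silylates the congested acyloin hydroxyl under non-enolising conditions, which blocks ketol shift and C10 epimerisation.

Step 12
Reactants: 17 the acyclic bromo triene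
Product: 19 (2R,4E,6S,11R)-2,6-bis(tert-butyldimethylsilyloxy)-4,12,12-trimethyl-8-methylidene-11-[2-(triethylsilyloxy)ethyl]cyclododec-4-en-1-one, via B-alkyl-9-BBN adduct 18 (not isolated)
Conditions: 9-BBN-H (1.5 equiv), THF, 23 °C; H2O; then slow addition to PdCl2(dppf) (15 mol %), AsPh3 (30 mol %), Cs2CO3 (4 equiv), DMF/THF/H2O, 2 mM, 50 °C
Reagents that add atoms: none
Why: 9-BBN adds to the only monosubstituted alkene (bromoalkene, trisubstituted alkene and the doubly flanked ketone react far more slowly), and B-alkyl Suzuki–Miyaura coupling of the C3 borane to the C4 alkenyl bromide at high dilution closes the twelve-membered ring, a known macrocyclisation type that forms no stereocentre and leaves the 4-methylidene group in place.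

Step 13
Reactants: 19 the macrocyclic TES ether
Product: 20 (2R,4E,6S,11R)-2,6-bis(tert-butyldimethylsilyloxy)-11-(2-hydroxyethyl)-4,12,12-trimethyl-8-methylidenecyclododec-4-en-1-one
Conditions: AcOH/THF/H2O 3:3:1, 0 → 23 °C
Reagents that add atoms: none
Why: Acid hydrolysis differentiates silyl ethers by size and position, so the primary TES ether is cleaved far faster than the two secondary TBS ethers, and the alcohol-free medium avoids ketal formation between O13 and C11.

Step 14
Reactants: 20 the C13 alcohol
Product: 21 (2R,4E,6S,11R)-2,6-bis(tert-butyldimethylsilyloxy)-11-(2-iodoethyl)-4,12,12-trimethyl-8-methylidenecyclododec-4-en-1-one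
Conditions: I2, PPh3, imidazole, CH2Cl2, 0 °C
Reagents that add atoms: iodine, II
Why: Appel-type iodination of the primary alcohol, which is drawn out of any hemiketal form; the near-neutral conditions leave C10 and the alkenes untouched.

Step 15
Reactants: 21 the C13 iodide; 22 methyl diethylphosphonoacetate
Product: 23 the twelve-membered C11 ketone of 21 in which the iodoethyl group has become a 3-(diethoxyphosphoryl)-4-methoxy-4-oxobutyl chain on C1 (1R,6S,10R,7E; both C12 epimers)
Conditions: 22 (3 equiv), NaH (2.8 equiv), DMF, 0 °C; then 21, 45 °C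
Reagents that add atoms: methyl diethylphosphonoacetate (22), COC(=O)CP(=O)(OCC)OCC
Why: SN2 alkylation of the soft sodium phosphonoacetate anion by the primary iodide forms C12–C13; the anion is too weak a base to enolise the ketone and too bulky to olefinate it intermolecularly, excess 22 suppresses dialkylation, and C12 arises as an inconsequential epimer mixture.

Step 16
Reactants: 23 the macrocyclic keto phosphonoacetate
Product: 24 bicyclo[9.3.1]pentadecatriene methyl ester: ring A cyclohexene with C11=C12 and CO2Me (C18) on C12, bridged from C1 to C11 by the C2–C10 chain, TBS ethers at O6 and O10 (1R,6S,10R,7E)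
Conditions: LiCl (10 equiv, dried), DBU (5 equiv), MeCN, 5 mM, 23 → 60 °C
Reagents that add atoms: none
Why: Lithium-assisted deprotonation by DBU (Masamune–Roush conditions) turns both C12 epimers into one stabilised phosphonoenolate whose C12 adds to the C11 carbonyl, and the β-alkoxyphosphonate closes to an oxaphosphetane that collapses irreversibly with loss of lithium diethyl phosphate to give C11=C12. The closest known reaction type is the intramolecular Horner–Wadsworth–Emmons cyclisation of 7-oxo-2-phosphonoalkanoates to cyclohex-1-enecarboxylates. Ring A closes by a 6-exo-trig attack (C12 onto C11=O through C13, C14, C1 and C15), assisted by the C15 gem-dialkyl effect and by inductive activation of the ketone by O10. No stereocentre is created, since C12 becomes planar and the ring forces C10 and C18 onto the same side of the new alkene. The selectivity needed is deprotonation at C12 and not at C10–H, and it is secured because the phosphonoacetate is more acidic than the hindered α-silyloxy ketone by many pK units, so an amidine base does not enolise the ketone and C10 keeps its configuration. The lithium counter-ion holds the C11 alkoxide tightly and so disfavours O10-to-O11 silyl migration before phosphate loss.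

Step 17
Reactants: 24 the bicyclic ester
Product: 26 6-hydroxy butenolide (6-O-deacetyl target; 1R,6S,10R,7E), via dihydroxy ester 25 (not isolated)
Conditions: HF·pyridine, pyridine, THF, 0 → 23 °C
Reagents that add atoms: none
Why: Fluoride-driven desilylation under mildly acidic conditions; the freed O10 hydroxyl sits cis to the C18 ester on the tetrasubstituted alkene and closes the butenolide spontaneously by 5-exo-trig transesterification, while the non-basic medium avoids deprotonation of the butenolide γ-position (C10–H).

Step 18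
Reactants: 26 the 6-hydroxy butenolide
Product: 27 target CNP0289913.1 (1R,6S,10R,7E)
Conditions: Ac2O, pyridine, DMAP (cat.), CH2Cl2, 0 → 23 °C
Reagents that add atoms: acetic anhydride, CC(=O)OC(C)=O
Why: DMAP-catalysed acylation of the only remaining hydroxyl group (allylic O6), which proceeds at oxygen and therefore retains C6.

Compound list
1 | 5,6-dihydro-2H-pyran-2-one | O=C1C=CCCO1 | starting material
2 | potassium vinyltrifluoroborate | C=C[B-](F)(F)F.[K+] | starting material
3 | (R)-4-vinyltetrahydro-2H-pyran-2-one | O=C1OCC[C@@H](C=C)C1 | intermediate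
4 | (4S)-3-methyl-4-vinyltetrahydro-2H-pyran-2-one, C3 epimers (not isolated) | O=C1OCC[C@@H](C=C)C1C | intermediate
5 | (S)-3,3-dimethyl-4-vinyltetrahydro-2H-pyran-2-one | O=C1OCC[C@@H](C=C)C1(C)C | intermediate
6 | (S)-4-(2-hydroxyethyl)-3,3-dimethylhex-5-en-2-one | CC(=O)C(C)(C)[C@H](C=C)CCO | intermediate
7 | (S)-3,3-dimethyl-4-[2-(triethylsilyloxy)ethyl]hex-5-en-2-one | CC(=O)C(C)(C)[C@H](C=C)CCO[Si](CC)(CC)CC | intermediate
8 | 3-methylbut-2-enal | CC(C)=CC=O | starting material
9 | 2,3-dibromopropene | C=C(Br)CBr | starting material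
10 | (S)-2-bromo-6-methyl-4-(trimethylsilyloxy)hepta-1,5-diene (not isolated) | C=C(Br)C[C@H](O[Si](C)(C)C)C=C(C)C | intermediate
11 | (S)-2-bromo-6-methylhepta-1,5-dien-4-ol | C=C(Br)C[C@H](O)C=C(C)C | intermediate
12 | (S)-2-bromo-4-(tert-butyldimethylsilyloxy)-6-methylhepta-1,5-diene | C=C(Br)C[C@H](O[Si](C)(C)C(C)(C)C)C=C(C)C | intermediate
13 | (2E,4S)-6-bromo-4-(tert-butyldimethylsilyloxy)-2-methylhepta-2,6-dien-1-ol | C=C(Br)C[C@H](O[Si](C)(C)C(C)(C)C)/C=C(C)/CO | intermediate
14 | (4S,5E)-2,7-dibromo-4-(tert-butyldimethylsilyloxy)-6-methylhepta-1,5-diene | C=C(Br)C[C@H](O[Si](C)(C)C(C)(C)C)/C=C(C)/CBr | intermediate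
15 | acyclic C11 ketone (3S,8E,10S) | C=C[C@H](CCO[Si](CC)(CC)CC)C(C)(C)C(=O)CC/C(C)=C/[C@@H](O[Si](C)(C)C(C)(C)C)CC(Br)=C | intermediate
16 | acyclic 10R acyloin (3S,6R,8E,10S) | C=C[C@H](CCO[Si](CC)(CC)CC)C(C)(C)C(=O)[C@@H](C/C(C)=C/[C@@H](O[Si](C)(C)C(C)(C)C)CC(Br)=C)O | intermediate
17 | acyclic bis-TBS, TES bromo triene ketone | C=C[C@H](CCO[Si](CC)(CC)CC)C(C)(C)C(=O)[C@@H](C/C(C)=C/[C@@H](O[Si](C)(C)C(C)(C)C)CC(Br)=C)O[Si](C)(C)C(C)(C)C | intermediate
18 | C3 B-alkyl-9-BBN adduct of 17 (not isolated) | C1CC2CCCC(C1)B2CC[C@H](CCO[Si](CC)(CC)CC)C(C)(C)C(=O)[C@@H](C/C(C)=C/[C@@H](O[Si](C)(C)C(C)(C)C)CC(Br)=C)O[Si](C)(C)C(C)(C)C | intermediate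
19 | twelve-membered ketone, C13 TES ether | C=C1CC[C@H](CCO[Si](CC)(CC)CC)C(C)(C)C(=O)[C@@H](C/C(C)=C/[C@@H](O[Si](C)(C)C(C)(C)C)C1)O[Si](C)(C)C(C)(C)C | intermediate
20 | twelve-membered ketone, C13 alcohol | C=C1CC[C@H](CCO)C(C)(C)C(=O)[C@@H](C/C(C)=C/[C@@H](O[Si](C)(C)C(C)(C)C)C1)O[Si](C)(C)C(C)(C)C | intermediate
21 | twelve-membered ketone, C13 iodide | C=C1CC[C@H](CCI)C(C)(C)C(=O)[C@@H](C/C(C)=C/[C@@H](O[Si](C)(C)C(C)(C)C)C1)O[Si](C)(C)C(C)(C)C | intermediate
22 | methyl diethylphosphonoacetate | COC(=O)CP(=O)(OCC)OCC | starting material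
23 | twelve-membered C11 ketone with phosphonoacetate chain (C12 epimers) | C=C1CC[C@H](CCC(C(=O)OC)P(=O)(OCC)OCC)C(C)(C)C(=O)[C@@H](C/C(C)=C/[C@@H](O[Si](C)(C)C(C)(C)C)C1)O[Si](C)(C)C(C)(C)C | intermediate
24 | bicyclic C18 methyl ester bis-TBS ether | C=C1CC[C@@H]2CCC(C(=O)OC)=C([C@@H](C/C(C)=C/[C@@H](O[Si](C)(C)C(C)(C)C)C1)O[Si](C)(C)C(C)(C)C)C2(C)C | intermediate
25 | bicyclic 6,10-dihydroxy methyl ester (not isolated) | C=C1CC[C@@H]2CCC(C(=O)OC)=C([C@@H](C/C(C)=C/[C@@H](O)C1)O)C2(C)C | intermediate
26 | 6-hydroxy butenolide | C=C1CC[C@@H]2CCC3=C([C@@H](C/C(C)=C/[C@@H](O)C1)OC3=O)C2(C)C | intermediate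
27 | CNP0289913.1 | C=C1CC[C@@H]2CCC3=C([C@@H](C/C(C)=C/[C@@H](OC(C)=O)C1)OC3=O)C2(C)C | target

Total step count: 18. Longest linear sequence: 14 (steps 1–4 or steps 5–8, then steps 9–18).

Steps most likely to fail

Step 16 (key step). The fully substituted C12 carbanion may fail to add to a carbonyl flanked by the C15 quaternary centre and the C10 silyloxy methine, or the adduct may revert faster than it loses phosphate. The fallback sets out from 20 and rejoins the route at 24. It replaces the tertiary carbanion by a less hindered secondary ester enolate and splits bond formation from alkene formation.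
- Dess–Martin oxidation of 20 gives the C13 aldehyde F1.
- Wittig reaction with methyl (triphenylphosphoranylidene)acetate gives the E-enoate F2.
- Conjugate reduction with [(Ph3P)CuH]6 in toluene generates a copper enolate at C12, which closes ring A on the C11 ketone in a tandem conjugate reduction–aldol cyclisation. This gives the β-hydroxy ester F3 (C11 and C12 epimers are of no consequence).
- Dehydration with SOCl2/pyridine removes the acidic C12–H and gives 24.

Step 12. Oligomerisation, protodeboronation or β-hydride elimination may outrun the transannular coupling. The fallback sets out from 7 and 13 and rejoins at 19. It forms the same two C–C bonds in the reverse order.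
- Hydroboration of 7 with 9-BBN gives the borane F4.
- Intermolecular coupling of F4 to the alkenyl bromide of 13 (PdCl2(dppf), Cs2CO3) gives the seco allylic alcohol F5.
- Appel bromination gives the allylic bromide F6.
- Slow addition of F6 to LiHMDS in THF at high dilution closes the ring at C9–C10 by intramolecular enolate alkylation, giving the macrocyclic ketone F7.
- Hydroxylation as in step 10 (with whichever oxaziridine antipode sets 10R here) gives the macrocyclic acyloin F8, and TBSOTf/2,6-lutidine then gives 19.

Step 10. Oxygen transfer may show poor facial selectivity, so that C10 is not controlled. The fallback sets out from 16 (used as its epimer mixture, for which an achiral N-sulfonyloxaziridine suffices) and comes back to 16. It moves the stereodefining event from C–O bond formation to carbonyl reduction.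
- Dess–Martin oxidation gives the 1,2-diketone F9.
- Corey–Bakshi–Shibata reduction with the (S)-methyl oxazaborolidine and catecholborane at −78 °C reduces only the unhindered C10 carbonyl. The pivaloyl-like acyl group acts as the large substituent, which gives 10R by analogy with aryl alkyl ketones. The alkenes are not hydroborated by catecholborane at this temperature.

Further compounds
F1 | step 16 | twelve-membered ketone, C13 aldehyde | C=C1CC[C@H](CC=O)C(C)(C)C(=O)[C@@H](C/C(C)=C/[C@@H](O[Si](C)(C)C(C)(C)C)C1)O[Si](C)(C)C(C)(C)C
F2 | step 16 | twelve-membered ketone with (E)-4-methoxy-4-oxobut-2-enyl chain on C1 | C=C1CC[C@H](C/C=C/C(=O)OC)C(C)(C)C(=O)[C@@H](C/C(C)=C/[C@@H](O[Si](C)(C)C(C)(C)C)C1)O[Si](C)(C)C(C)(C)C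
F3 | step 16 | bicyclic 11-hydroxy C18 methyl ester (C11, C12 epimers) | C=C1CC[C@@H]2CCC(C(=O)OC)C(O)([C@@H](C/C(C)=C/[C@@H](O[Si](C)(C)C(C)(C)C)C1)O[Si](C)(C)C(C)(C)C)C2(C)C
F4 | step 12 | C3 B-alkyl-9-BBN adduct of 7 | CC(=O)C(C)(C)[C@H](CCB1C2CCCC1CCC2)CCO[Si](CC)(CC)CC
F5 | step 12 | seco methyl ketone with C9 allylic alcohol | CC(=O)C(C)(C)[C@H](CCC(=C)C[C@H](O[Si](C)(C)C(C)(C)C)/C=C(C)/CO)CCO[Si](CC)(CC)CC
F6 | step 12 | seco methyl ketone with C9 allylic bromide | CC(=O)C(C)(C)[C@H](CCC(=C)C[C@H](O[Si](C)(C)C(C)(C)C)/C=C(C)/CBr)CCO[Si](CC)(CC)CC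
F7 | step 12 | twelve-membered ketone unsubstituted at C10 | C=C1CC[C@H](CCO[Si](CC)(CC)CC)C(C)(C)C(=O)CC/C(C)=C/[C@@H](O[Si](C)(C)C(C)(C)C)C1
F8 | step 12 | twelve-membered 10R acyloin | C=C1CC[C@H](CCO[Si](CC)(CC)CC)C(C)(C)C(=O)[C@@H](C/C(C)=C/[C@@H](O[Si](C)(C)C(C)(C)C)C1)O
F9 | step 10 | acyclic C10,C11 diketone | C=C[C@H](CCO[Si](CC)(CC)CC)C(C)(C)C(=O)C(=O)C/C(C)=C/[C@@H](O[Si](C)(C)C(C)(C)C)CC(Br)=C
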